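The C40 polyene is cut at C11=C12 into a C25 ψ-chain phosphonium salt and a C15 ring aldehyde; the ring's trans-3,4-diol is traced back to safranal. The key step exploits the cis-disubstituted C3=C4 bond of the six-membered ring, the distal double bond of the C3=C4–C5=C6–C7=O dienal: a chiral (salen)MnCl catalyst lays one oxygen across it, which fixes C3 in its final R configuration and arms C4 for inversion by water. The precursor is safranal itself, achiral and commercial, whose tetrasubstituted, formyl-bearing C5=C6 bond is left untouched.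

Key step: step 1

Remark: carotenoid locants are used throughout (ring C1–C6, chain C7–C15, primed locants for the ψ half); metal alkoxides that are only protonated on work-up are not counted as separate compounds.

Step 1
Reactants: 1 safranal
Product: 2 (3R,4S)-3,4-epoxy-3,4-dihydrosafranal
Conditions: (S,S)-(salen)MnCl [(S,S)-N,N'-bis(3,5-di-tert-butylsalicylidene)-1,2-cyclohexanediaminomanganese chloride, trivalent manganese] (5 mol%), mCPBA (2 equiv), NMO (5 equiv), CH2Cl2, −78 °C
Reagents that add atoms: m-chloroperbenzoic acid (mCPBA), OOC(=O)c1cccc(Cl)c1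
Why: The peracid, buffered by NMO, oxidises the trivalent manganese complex to a pentavalent oxomanganese species that approaches the cis C3=C4 bond side-on and transfers its oxygen, forming C3–O first and C4–O through a C4 radical stabilised by the C5=C6–C7=O unit. This is a Jacobsen–Katsuki epoxidation, closest to the known cases of cis-cinnamates, cis-dienoates, 1,2-dihydronaphthalene and cyclic 1,3-dienes. The only ring formed is the oxirane, closed by collapse of the C4 radical onto the manganese-bound oxygen (three-membered closure by oxygen-atom transfer); because C3=C4 is endocyclic the fusion can only be cis, so the cis-to-trans leakage of acyclic conjugated alkenes cannot occur. C3 and C4 are set together by the catalyst's choice of alkene face, the achiral substrate offering one C1 methyl group to each face; the (S,S) ligand is chosen by analogy with 1,2-dihydronaphthalene and indene, where it gives the (1S,2R) oxide with C4 here in the place of the benzylic carbon, and the sense is to be checked on diol 3 by Mosher ester analysis. The step needs site selectivity for C3=C4 over C5=C6 and over the formyl group: C5=C6 is tetrasubstituted, directly deactivated by the formyl group and flanked by the C1 gem-dimethyl and C5 methyl groups, and at −78 °C the buffered peracid is expected neither to epoxidise the diene without the catalyst nor to attack the hindered conjugated aldehyde.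

Step 2
Reactants: 2 (3R,4S)-3,4-epoxy-3,4-dihydrosafranal
Product: 3 (3R,4R)-3,4-dihydroxy-2,6,6-trimethylcyclohex-1-ene-1-carbaldehyde
Conditions: HClO4 (cat.), THF/H2O 3:1, 0 °C → rt
Reagents that add atoms: water, O
Why: Acid-catalysed anti hydrolysis of a vinyl oxirane, in which water should attack the protonated epoxide at C4, the allylic carbon γ to the formyl group and so activated for borderline SN2 displacement, while trans-diaxial attack at C3 is screened by the axial C1 methyl group, so that C4 is inverted to R, C3 keeps its R configuration and the trans-diol results.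

Step 3
Reactants: 3 (3R,4R)-3,4-dihydroxy-2,6,6-trimethylcyclohex-1-ene-1-carbaldehyde
Product: 4 (3R,4R)-3,4-bis(tert-butyldimethylsilyloxy)-2,6,6-trimethylcyclohex-1-ene-1-carbaldehyde
Conditions: TBSOTf (2.5 equiv), 2,6-lutidine, CH2Cl2, −78 → 0 °C
Reagents that add atoms: tert-butyldimethylsilyl trifluoromethanesulfonate (TBSOTf), CC(C)(C)[Si](C)(C)OS(=O)(=O)C(F)(F)F
Why: Silylation of secondary alcohols with a silyl triflate and a hindered pyridine base, which should be fast even for the allylic C4 hydroxyl beside the C5 methyl group and leaves the formyl group (no α-hydrogen) and both stereocentres untouched.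

Step 4
Reactants: 4 (3R,4R)-3,4-bis(tert-butyldimethylsilyloxy)-2,6,6-trimethylcyclohex-1-ene-1-carbaldehyde, 5 diethyl [(2E)-3-cyano-2-methylprop-2-en-1-yl]phosphonate
Product: 7 (2E,4E)-5-[(3R,4R)-3,4-bis(tert-butyldimethylsilyloxy)-2,6,6-trimethylcyclohex-1-en-1-yl]-3-methylpenta-2,4-dienenitrile, via sodium phosphonate 6 (not isolated)
Conditions: 5, NaH, THF, 0 °C; then 4, 0 °C → rt
Reagents that add atoms: none
Why: Horner–Wadsworth–Emmons olefination in which the vinylogous cyanomethylphosphonate anion adds through its α-carbon to the hindered aldehyde and should give the E C7=C8 bond, the C9=C10 bond being expected mainly E and any 9Z isomer being removed by chromatography after step 5.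

Step 5
Reactants: 7 (2E,4E)-5-[(3R,4R)-3,4-bis(tert-butyldimethylsilyloxy)-2,6,6-trimethylcyclohex-1-en-1-yl]-3-methylpenta-2,4-dienenitrile
Product: 9 (2E,4E)-5-[(3R,4R)-3,4-bis(tert-butyldimethylsilyloxy)-2,6,6-trimethylcyclohex-1-en-1-yl]-3-methylpenta-2,4-dienal, via N-aluminated imine 8 (not isolated)
Conditions: i-Bu2AlH, hexane/CH2Cl2, −78 °C; then wet SiO2, 0 °C
Reagents that add atoms: water, O
Why: Partial reduction of the conjugated nitrile by i-Bu2AlH should stop at the N-aluminated imine at −78 °C, and mild hydrolysis on work-up releases the aldehyde (nitrile-to-aldehyde reduction), the silyl ethers being inert to the hydride.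

Step 6
Reactants: 10 pseudoionone
Product: 11 (4E,6E)-3,7,11-trimethyldodeca-1,4,6,10-tetraen-3-ol (racemic)
Conditions: CH2=CHMgBr, THF, −20 → 0 °C; aq NH4Cl
Reagents that add atoms: vinylmagnesium bromide, C=C[Mg]Br
Why: Grignard 1,2-addition to the methyl ketone of the dienone, whose carbonyl carbon is far more accessible than the β- and δ-positions; the new carbinol centre is racemic and is erased in step 7.

Step 7
Reactants: 11 (4E,6E)-3,7,11-trimethyldodeca-1,4,6,10-tetraen-3-ol (racemic)
Product: 12 [(2E,4E,6E)-3,7,11-trimethyldodeca-2,4,6,10-tetraen-1-yl]triphenylphosphonium bromide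
Conditions: PPh3·HBr, MeOH, 0 °C → rt
Reagents that add atoms: triphenylphosphine hydrobromide, [Br-].c1ccc(cc1)[PH+](c1ccccc1)c1ccccc1
Why: Acid-promoted ionisation of the tertiary allylic alcohol gives a delocalised cation that triphenylphosphine should capture at the unhindered primary terminus (SN1' allylic transposition to a Wittig salt), forming the thermodynamically preferred E C9'=C10' bond, with crystallisation planned to remove the minor 9'Z salt.

Step 8
Reactants: 12 [(2E,4E,6E)-3,7,11-trimethyldodeca-2,4,6,10-tetraen-1-yl]triphenylphosphonium bromide, 13 (2E,4E,6E)-2,7-dimethylocta-2,4,6-trienedial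
Product: 16 (2E,4E,6E,8E,10E,12E,14E)-2,7,11,15,19-pentamethylicosa-2,4,6,8,10,12,14,18-octaenal, via C15 ylide 14 (not isolated), via 8Z aldehyde 15 (not isolated)
Conditions: 13 (3 equiv), NaOMe (slow addition), CH2Cl2/MeOH, 0 °C; then I2 (cat.), n-heptane, daylight, rt
Reagents that add atoms: none
Why: Wittig olefination in which the ylide, generated slowly in excess dialdehyde, should react only once because the product aldehyde is conjugated to a longer polyene and less electrophilic than 13; the C11'=C12' bond forms as an E/Z mixture that iodine-catalysed equilibration is expected to converge on the all-E aldehyde.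

Step 9
Reactants: 16 (2E,4E,6E,8E,10E,12E,14E)-2,7,11,15,19-pentamethylicosa-2,4,6,8,10,12,14,18-octaenal
Product: 17 (2E,4E,6E,8E,10E,12E,14E)-2,7,11,15,19-pentamethylicosa-2,4,6,8,10,12,14,18-octaen-1-ol
Conditions: NaBH4, EtOH/THF, 0 °C
Reagents that add atoms: none
Why: Borohydride 1,2-reduction of the polyenal to the primary allylic alcohol, which should not touch the polyene.

Step 10
Reactants: 17 (2E,4E,6E,8E,10E,12E,14E)-2,7,11,15,19-pentamethylicosa-2,4,6,8,10,12,14,18-octaen-1-ol
Product: 18 [(2E,4E,6E,8E,10E,12E,14E)-2,7,11,15,19-pentamethylicosa-2,4,6,8,10,12,14,18-octaen-1-yl]triphenylphosphonium bromide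
Conditions: PPh3·HBr, CH2Cl2/MeOH, 0 °C → rt, dark
Reagents that add atoms: triphenylphosphine hydrobromide, [Br-].c1ccc(cc1)[PH+](c1ccccc1)c1ccccc1
Why: The allylic alcohol ionises under HBr to a polyenyl cation that triphenylphosphine should trap at the primary C12 terminus, as in the conversion of retinol into its Wittig salt (SN1-type phosphonium salt formation), keeping the all-E conjugated chain.

Step 11
Reactants: 18 [(2E,4E,6E,8E,10E,12E,14E)-2,7,11,15,19-pentamethylicosa-2,4,6,8,10,12,14,18-octaen-1-yl]triphenylphosphonium bromide, 9 (2E,4E)-5-[(3R,4R)-3,4-bis(tert-butyldimethylsilyloxy)-2,6,6-trimethylcyclohex-1-en-1-yl]-3-methylpenta-2,4-dienal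
Product: 21 (all-E,3R,4R)-3,4-bis(tert-butyldimethylsilyloxy)-β,ψ-carotene, via C25 ylide 19 (not isolated), via 11Z isomer 20 (not isolated)
Conditions: NaOMe, CH2Cl2/MeOH, 0 °C → rt; then n-heptane, reflux, N2, dark
Reagents that add atoms: none
Why: Wittig olefination of the C15 aldehyde with the semi-stabilised C25 ylide forms C11=C12 as an E/Z mixture, and the 11Z isomer, crowded by the C13 methyl group, is expected to isomerise thermally to the all-E polyene in hot heptane, while the silyl ethers tolerate methoxide at 0 °C and C3 and C4 are remote from the reaction.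

Step 12
Reactants: 21 (all-E,3R,4R)-3,4-bis(tert-butyldimethylsilyloxy)-β,ψ-carotene
Product: 22 (all-E,3R,4R)-β,ψ-carotene-3,4-diol
Conditions: Bu4NF, THF, 0 °C → rt, dark
Reagents that add atoms: none
Why: Fluoride-mediated desilylation of both silyl ethers under non-acidic conditions, which should avoid ionisation of the allylic C4–O bond of the polyene and leaves C3 and C4 unchanged.

Compound list
1 | safranal (2,6,6-trimethylcyclohexa-1,3-diene-1-carbaldehyde) | O=CC1=C(C)C=CCC1(C)C | starting material
2 | (3R,4S)-3,4-epoxy-3,4-dihydrosafranal [(1S,6R)-2,4,4-trimethyl-7-oxabicyclo[4.1.0]hept-2-ene-3-carbaldehyde] | O=CC1=C(C)[C@@H]2O[C@@H]2CC1(C)C | intermediate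
3 | (3R,4R)-3,4-dihydroxy-2,6,6-trimethylcyclohex-1-ene-1-carbaldehyde | O=CC1=C(C)[C@@H](O)[C@H](O)CC1(C)C | intermediate
4 | (3R,4R)-3,4-bis(tert-butyldimethylsilyloxy)-2,6,6-trimethylcyclohex-1-ene-1-carbaldehyde | O=CC1=C(C)[C@@H](O[Si](C)(C)C(C)(C)C)[C@H](O[Si](C)(C)C(C)(C)C)CC1(C)C | intermediate
5 | diethyl [(2E)-3-cyano-2-methylprop-2-en-1-yl]phosphonate (commercial, may contain the 2Z isomer) | CCOP(=O)(OCC)C/C(C)=C/C#N | starting material
6 | sodium salt of the α-carbanion of 5 (delocalised) | CCOP(=O)(OCC)[CH-]C(C)=CC#N.[Na+] | intermediate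
7 | (2E,4E)-5-[(3R,4R)-3,4-bis(tert-butyldimethylsilyloxy)-2,6,6-trimethylcyclohex-1-en-1-yl]-3-methylpenta-2,4-dienenitrile | N#C/C=C(C)/C=C/C1=C(C)[C@@H](O[Si](C)(C)C(C)(C)C)[C@H](O[Si](C)(C)C(C)(C)C)CC1(C)C | intermediate
8 | N-(diisobutylaluminio)imine of aldehyde 9 | CC(C)C[Al](CC(C)C)N=C/C=C(C)/C=C/C1=C(C)[C@@H](O[Si](C)(C)C(C)(C)C)[C@H](O[Si](C)(C)C(C)(C)C)CC1(C)C | intermediate
9 | (2E,4E)-5-[(3R,4R)-3,4-bis(tert-butyldimethylsilyloxy)-2,6,6-trimethylcyclohex-1-en-1-yl]-3-methylpenta-2,4-dienal | O=C/C=C(C)/C=C/C1=C(C)[C@@H](O[Si](C)(C)C(C)(C)C)[C@H](O[Si](C)(C)C(C)(C)C)CC1(C)C | intermediate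
10 | pseudoionone [(3E,5E)-6,10-dimethylundeca-3,5,9-trien-2-one] | CC(C)=CCC/C(C)=C/C=C/C(C)=O | starting material
11 | (4E,6E)-3,7,11-trimethyldodeca-1,4,6,10-tetraen-3-ol (racemic at C3) | CC(C)=CCC/C(C)=C/C=C/C(C)(O)C=C | intermediate
12 | [(2E,4E,6E)-3,7,11-trimethyldodeca-2,4,6,10-tetraen-1-yl]triphenylphosphonium bromide | CC(C)=CCC/C(C)=C/C=C/C(C)=C/C[P+](c1ccccc1)(c1ccccc1)c1ccccc1.[Br-] | intermediate
13 | (2E,4E,6E)-2,7-dimethylocta-2,4,6-trienedial | O=C/C(C)=C/C=C/C=C(C)/C=O | starting material
14 | ylide of 12 [(2E,4E,6E)-3,7,11-trimethyldodeca-2,4,6,10-tetraen-1-ylidene]triphenylphosphorane | CC(C)=CCC/C(C)=C/C=C/C(C)=C/C=P(c1ccccc1)(c1ccccc1)c1ccccc1 | intermediate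
15 | (2E,4E,6E,8Z,10E,12E,14E)-2,7,11,15,19-pentamethylicosa-2,4,6,8,10,12,14,18-octaenal | CC(C)=CCC/C(C)=C/C=C/C(C)=C/C=C\C(C)=C\C=C\C=C(C)\C=O | intermediate
16 | (2E,4E,6E,8E,10E,12E,14E)-2,7,11,15,19-pentamethylicosa-2,4,6,8,10,12,14,18-octaenal (formyl carbon = C12 of the target) | CC(C)=CCC/C(C)=C/C=C/C(C)=C/C=C/C(C)=C/C=C/C=C(C)/C=O | intermediate
17 | (2E,4E,6E,8E,10E,12E,14E)-2,7,11,15,19-pentamethylicosa-2,4,6,8,10,12,14,18-octaen-1-ol | CC(C)=CCC/C(C)=C/C=C/C(C)=C/C=C/C(C)=C/C=C/C=C(C)/CO | intermediate
18 | [(2E,4E,6E,8E,10E,12E,14E)-2,7,11,15,19-pentamethylicosa-2,4,6,8,10,12,14,18-octaen-1-yl]triphenylphosphonium bromide | CC(C)=CCC/C(C)=C/C=C/C(C)=C/C=C/C(C)=C/C=C/C=C(C)/C[P+](c1ccccc1)(c1ccccc1)c1ccccc1.[Br-] | intermediate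
19 | ylide of 18 | CC(C)=CCC/C(C)=C/C=C/C(C)=C/C=C/C(C)=C/C=C/C=C(C)/C=P(c1ccccc1)(c1ccccc1)c1ccccc1 | intermediate
20 | (11Z,3R,4R)-3,4-bis(tert-butyldimethylsilyloxy)-β,ψ-carotene | CC(C)=CCC/C(C)=C/C=C/C(C)=C/C=C/C(C)=C/C=C/C=C(C)/C=C\C=C(C)\C=C\C1=C(C)[C@@H](O[Si](C)(C)C(C)(C)C)[C@H](O[Si](C)(C)C(C)(C)C)CC1(C)C | intermediate
21 | (all-E,3R,4R)-3,4-bis(tert-butyldimethylsilyloxy)-β,ψ-carotene | CC(C)=CCC/C(C)=C/C=C/C(C)=C/C=C/C(C)=C/C=C/C=C(C)/C=C/C=C(C)/C=C/C1=C(C)[C@@H](O[Si](C)(C)C(C)(C)C)[C@H](O[Si](C)(C)C(C)(C)C)CC1(C)C | intermediate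
22 | (all-E,3R,4R)-β,ψ-carotene-3,4-diol | CC(C)=CCC/C(C)=C/C=C/C(C)=C/C=C/C(C)=C/C=C/C=C(C)/C=C/C=C(C)/C=C/C1=C(C)[C@@H](O)[C@H](O)CC1(C)C | target

Total step count: 12. Longest linear sequence: 7 steps (steps 1–5, 11 and 12 from safranal; equally steps 6–12 from pseudoionone).

Steps most likely to fail

Step 1. The catalyst may discriminate the two faces of C3=C4 poorly, or the peracid may consume the formyl group, so that 2 would be obtained in low enantiomeric purity or low amount. Fallback: setting out from 1, epoxidation without a chiral catalyst (mCPBA, NaHCO3, CH2Cl2, 0 °C) would give racemic cis-3,4-epoxy-3,4-dihydrosafranal F1. Hydrolysis as in step 2 would give the racemic trans-diol F2. Lipase-catalysed acylation (Burkholderia cepacia lipase, vinyl acetate, t-BuOMe, rt) is then expected to acylate the (3R,4R) enantiomer at the less hindered C3 hydroxyl, by the empirical rule for secondary carbinols and by analogy with trans-cyclohexane-1,2-diol. This would give the (3R,4R)-3-O-acetyl diol F3, separable from the unreacted (3S,4S)-diol; the assignment would be confirmed before use. Methanolysis of F3 (K2CO3, MeOH, 0 °C) comes back to the route at 3.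

Step 2. Under strong acid the oxirane may rearrange to a ketone by hydride shift, or water may enter at C3 instead of C4, which would erode the enantiomeric purity of the trans-diol. Fallback: setting out from 2, opening with buffered carboxylate (NaOAc, AcOH, 40 °C) would deliver acetate at the allylic C4 with inversion and without a strong acid, giving the (3R,4R)-4-O-acetyl diol F4. Methanolysis (K2CO3, MeOH, 0 °C) comes back to the route at 3; acyl migration between O3 and O4 would be harmless because both esters give the same diol.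

Step 8. The ylide may condense with both formyl groups of the symmetrical dialdehyde, which would consume 12 as the C40 bis-olefin and complicate isolation of the mono-adduct. Fallback: setting out from 13, mono-acetalisation with neopentyl glycol (1 equiv, p-TsOH cat., toluene, rt) would give the mono(neopentyl glycol) acetal F5, with unreacted 13 and the bis-acetal separated and recycled. Wittig reaction of ylide 14 (from 12, NaOMe, CH2Cl2/MeOH, 0 °C) with F5, which has a single free formyl group, would give the C25 acetal F6 together with its 8Z isomer F7. Dilute H2SO4 in THF at rt would then release 16 and 15, and the iodine equilibration of step 8 comes back to the route at 16.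

Further compounds
F1 | step 1 | racemic cis-3,4-epoxy-3,4-dihydrosafranal | O=CC1=C(C)[C@@H]2O[C@@H]2CC1(C)C.O=CC1=C(C)[C@H]2O[C@H]2CC1(C)C
F2 | step 1 | racemic trans-3,4-dihydroxy-2,6,6-trimethylcyclohex-1-ene-1-carbaldehyde | O=CC1=C(C)[C@@H](O)[C@H](O)CC1(C)C.O=CC1=C(C)[C@H](O)[C@@H](O)CC1(C)C
F3 | step 1 | (1R,2R)-4-formyl-2-hydroxy-3,5,5-trimethylcyclohex-3-en-1-yl acetate [(3R,4R)-3-O-acetyl diol] | O=CC1=C(C)[C@@H](O)[C@H](OC(C)=O)CC1(C)C
F4 | step 2 | (1R,6R)-3-formyl-6-hydroxy-2,4,4-trimethylcyclohex-2-en-1-yl acetate [(3R,4R)-4-O-acetyl diol] | O=CC1=C(C)[C@@H](OC(C)=O)[C@H](O)CC1(C)C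
F5 | step 8 | (2E,4E,6E)-7-(5,5-dimethyl-1,3-dioxan-2-yl)-2-methylocta-2,4,6-trienal | O=C/C(C)=C/C=C/C=C(C)/C1OCC(C)(C)CO1
F6 | step 8 | neopentyl glycol acetal of 16 (all-E) | CC(C)=CCC/C(C)=C/C=C/C(C)=C/C=C/C(C)=C/C=C/C=C(C)/C1OCC(C)(C)CO1
F7 | step 8 | neopentyl glycol acetal of 15 (8Z isomer of F6) | CC(C)=CCC/C(C)=C/C=C/C(C)=C/C=C\C(C)=C\C=C\C=C(C)\C1OCC(C)(C)CO1
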